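## Retrosynthetic overview

- The C5 quaternary ether carbon (bearing Me and the 10-phenyldecyl chain) is installed last, by methyl delivery to the convex face of the cis-fused bicyclic oxocarbenium ion generated from the hemiketal.
- That hemiketal comes from hydrogenolysis of a benzyl-protected keto-lactone, and the free hydroxyl closes onto the ketone to form the tetrahydrofuran ring.
- The lactone forms before the tetrahydrofuran, by acid lactonization of a tertiary alcohol onto a methyl ester.
- The keto-lactone precursor is the TiCl4 chelation-controlled Mukaiyama aldol union of a C18 silyl enol ether (chain fragment) with a chiral α-benzyloxy methyl ketone (core fragment).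
- The chain is built from PhMgBr, 1,5-dibromopentane and 7-bromoheptene. The core fragment comes from (R)-α-hydroxy-γ-butyrolactone.

Assumption: (R)-α-hydroxy-γ-butyrolactone is obtainable as a single enantiomer.

## Route

**Step 1**
Reactants: 1 phenylmagnesium bromide; 2 1,5-dibromopentane (3 equiv)
Product: 3 (5-bromopentyl)benzene
Conditions: Li2CuCl4 (3 mol%), THF, 0 °C → rt
Reagents that add atoms: none
Why: Cu-catalysed Kumada coupling of an aryl Grignard with a primary alkyl bromide; excess dibromide suppresses bis-arylation.

**Step 2**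
Reactants: 3; 4 7-bromohept-1-ene
Product: 5 12-phenyldodec-1-ene
Conditions: (i) Mg, THF, reflux; (ii) 4, Li2CuCl4 (3 mol%), −10 °C → rt
Reagents that add atoms: none
Why: Cu-catalysed alkyl–alkyl Kumada coupling; the terminal alkene is untouched and the C10 chain is completed.

**Step 3**
Reactants: 5
Product: 6 12-phenyldodecan-2-one
Conditions: PdCl2 (10 mol%), CuCl, O2 (balloon), DMF/H2O 7:1, rt
Reagents that add atoms: water (O)
Why: Tsuji–Wacker oxidation, Markovnikov selective for a terminal alkene, gives the methyl ketone.

**Step 4**
Reactants: 6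
Product: 7 trimethyl[(12-phenyldodec-1-en-2-yl)oxy]silane
Conditions: LDA (1.1 equiv), THF, −78 °C; then TMSCl, −78 °C → rt
Reagents that add atoms: chlorotrimethylsilane, C[Si](C)(C)Cl
Why: Kinetic deprotonation occurs at the unhindered CH3, so the terminal silyl enol ether forms regioselectively.

**Step 5**
Reactants: 8 (R)-3-hydroxydihydrofuran-2(3H)-one [(R)-α-hydroxy-γ-butyrolactone]
Product: 9 (R)-3-(benzyloxy)dihydrofuran-2(3H)-one
Conditions: BnOC(=NH)CCl3, TfOH (5 mol%), CH2Cl2/cyclohexane, rt
Reagents that add atoms: benzyl trichloroacetimidate, N=C(OCc1ccccc1)C(Cl)(Cl)Cl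
Why: Acid-catalysed imidate benzylation avoids base, so the α-stereocentre (the future C3a) is not epimerised.

**Step 6**
Reactants: 9
Product: 10 (R)-3-(benzyloxy)-5-hydroxypentan-2-one (present mainly as its cyclic hemiketal)
Conditions: MeLi (1.05 equiv), THF, −78 °C, 1 h; aq. NH4Cl
Reagents that add atoms: methyllithium, C[Li]
Why: Addition to the lactone gives a stable tetrahedral hemiketal alkoxide at −78 °C, so it stops at the methyl ketone oxidation level and the stereocentre is untouched.

**Step 7**
Reactants: 10
Product: 11 (R)-3-(benzyloxy)-4-oxopentanoic acid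
Conditions: TEMPO (10 mol%), PhI(OAc)2 (2.5 equiv), MeCN/H2O 1:1, rt
Reagents that add atoms: water (O)
Why: TEMPO/BAIB oxidation takes the primary alcohol of the ring-opened tautomer to the acid; the ketone and benzyl ether survive.

**Step 8**
Reactants: 11
Product: 12 methyl (R)-3-(benzyloxy)-4-oxopentanoate
Conditions: TMSCHN2 (1.3 equiv), MeOH/PhMe, 0 °C
Reagents that add atoms: trimethylsilyldiazomethane, C[Si](C)(C)C=[N+]=[N-]
Why: Neutral esterification avoids enolisation of the α-alkoxy ketone.

**Step 9 (late coupling)**
Reactants: 7 (silyl enol ether); 12 (α-benzyloxy ketone)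
Product: 13 methyl (3R,4R)-3-(benzyloxy)-4-hydroxy-4-methyl-6-oxo-16-phenylhexadecanoate
Conditions: TiCl4 (1.1 equiv), CH2Cl2, −78 °C, 2 h; then 1 M HCl/THF, rt (removes any O-TMS)
Reagents that add atoms: none
Why: Mukaiyama aldol with Cram-chelate control. TiCl4 chelates the ketone oxygen and the OBn oxygen, and the enol ether attacks from the face carrying H, anti to CH2CO2Me. This sets the tertiary carbinol as (R) relative to the (R) benzyloxy carbon, which is the cis-fusion-compatible relationship.

**Step 10**
Reactants: 13
Product: 14 (4R,5R)-4-(benzyloxy)-5-methyl-5-(2-oxo-12-phenyldodecyl)dihydrofuran-2(3H)-one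
Conditions: p-TsOH·H2O (10 mol%), toluene, 50 °C, 4 h
Reagents that add atoms: none
Why: Acid-catalysed γ-lactonisation (transesterification, loss of MeOH) of the tertiary alcohol is favoured by the gem-disubstitution; both stereocentres are retained because no C–O bond at a stereocentre is broken.

**Step 11**
Reactants: 14
Product: 15 (3aR,6aR)-5-hydroxy-6a-methyl-5-(10-phenyldecyl)tetrahydrofuro[3,2-b]furan-2(3H)-one (hemiketal, C5 epimeric mixture)
Conditions: H2 (1 atm), Pd(OH)2/C, EtOAc, rt
Reagents that add atoms: none
Why: Hydrogenolysis of the benzyl ether frees the secondary alcohol, which closes onto the ketone (ring–chain hemiketalisation). The THF ring can only form cis-fused to the lactone, and the phenyl ring and lactone are unaffected at 1 atm.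

**Step 12**
Reactants: 15
Product: 16 (3aR,5S,6aR)-5,6a-dimethyl-5-(10-phenyldecyl)hexahydrofuro[3,2-b]furan-2-one (target)
Conditions: Me3Al (5 equiv), CH2Cl2, −78 → 0 °C; aq. Rochelle salt
Reagents that add atoms: trimethylaluminum, C[Al](C)C
Why: Lewis-acid ionisation of the hemiketal gives a cis-fused bicyclic oxocarbenium ion. Methyl is delivered to the convex (exo) face, anti to the folded lactone, so Me ends up exo (cis to the C6a-Me) and the decyl chain endo. This gives the (5S) quaternary ether; C3a and C6a were set earlier and are not touched.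

## Compound list

| No. | Name | SMILES | Role |
|---|---|---|---|
| 1 | phenylmagnesium bromide | Br[Mg]c1ccccc1 | starting material |
| 2 | 1,5-dibromopentane | BrCCCCCBr | starting material |
| 3 | (5-bromopentyl)benzene | BrCCCCCc1ccccc1 | intermediate |
| 4 | 7-bromohept-1-ene | C=CCCCCCBr | starting material |
| 5 | 12-phenyldodec-1-ene | C=CCCCCCCCCCCc1ccccc1 | intermediate |
| 6 | 12-phenyldodecan-2-one | CC(=O)CCCCCCCCCCc1ccccc1 | intermediate |
| 7 | silyl enol ether of 6 | C=C(O[Si](C)(C)C)CCCCCCCCCCc1ccccc1 | intermediate |
| 8 | (R)-α-hydroxy-γ-butyrolactone | O=C1OCC[C@H]1O | starting material |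
| 9 | (R)-3-(benzyloxy)dihydrofuran-2(3H)-one | O=C1OCC[C@H]1OCc1ccccc1 | intermediate |
| 10 | (R)-3-(benzyloxy)-5-hydroxypentan-2-one (open form) | OCC[C@@H](OCc1ccccc1)C(C)=O | intermediate |
| 11 | (R)-3-(benzyloxy)-4-oxopentanoic acid | OC(=O)C[C@@H](OCc1ccccc1)C(C)=O | intermediate |
| 12 | methyl (R)-3-(benzyloxy)-4-oxopentanoate | COC(=O)C[C@@H](OCc1ccccc1)C(C)=O | intermediate |
| 13 | aldol adduct (3R,4R) | COC(=O)C[C@@H](OCc1ccccc1)[C@](C)(O)CC(=O)CCCCCCCCCCc1ccccc1 | intermediate |
| 14 | benzyloxy keto-lactone (4R,5R) | C[C@]1(CC(=O)CCCCCCCCCCc2ccccc2)OC(=O)C[C@H]1OCc1ccccc1 | intermediate |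
| 15 | bicyclic hemiketal (C5 unspecified) | OC1(CCCCCCCCCCc2ccccc2)C[C@@]2(C)OC(=O)C[C@H]2O1 | intermediate |
| 16 | plakortolide ether | C[C@]1(CCCCCCCCCCc2ccccc2)C[C@@]2(C)OC(=O)C[C@H]2O1 | target |

## Totals

Total steps: 12. Longest linear sequence: 8 (for example steps 1–4, then 9–12; steps 5–8 then 9–12 is equally long).

## Three steps most likely to fail

1. **Step 12 (C5 methylation).** The convex-face selectivity may be modest, because the C6a-Me sits on that face and the hemiketal can also be methylated as its open ketone. Fallback: methylenate the ketone of 14 (Petasis Cp2TiMe2), remove the benzyl ether with BCl3, then do a Brønsted-acid 5-exo hydroalkoxylation so the exocyclic CH2 becomes the Me. Separate the C5 epimers by chromatography.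
2. **Step 9 (TiCl4 Mukaiyama aldol to a ketone).** Ketones are poor electrophiles, so the yield and chelation selectivity may suffer. Fallback: add 2-(10-phenyldecyl)allylzinc bromide to ketone 12 under Mg or Ti chelation to give the homoallylic tertiary alcohol, then cleave the alkene (OsO4/NaIO4) to the same β-hydroxy ketone.
3. **Step 10 (lactonisation of a tertiary β-hydroxy ketone).** Dehydration or retro-aldol may compete. Fallback: reverse the order, hydrogenolysing first so the ketone is masked as the cyclic hemiketal, then lactonise, using the tert-butyl ester (Boc2O/tBuOH in place of TMSCHN2 in step 8) with cold TFA.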